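## Analysis of the target

Dictyoceratin C (25) is a sesquiterpenoid phenol built on a trans-fused decalin (ring A = C1–C5 and C10, ring B = C5–C10). The decalin carries an exocyclic methylene (C11) on C4, methyl groups on C5, C8 and C9, and on C9 the benzylic carbon C15, which is bonded to C1′ of a methyl 4-hydroxybenzoate (OH on C2′, ester on C5′). The four stereocentres (5S, 8S, 9R, 10S) are contiguous and two of them, C5 and C9, are quaternary; the methyl groups on C5 and C9 are 1,3-diaxial on the β face, H-10 is axial on the α face, the C8 methyl is equatorial (β) and the arylmethyl group is equatorial (α). The sensitive groups are the 1,1-disubstituted C4=C11 olefin (acid moves it into ring A; hydrogenation and electrophiles destroy it), the methyl ester (hydride, hydrazine, hydroxide) and the free phenol (oxidants, radicals). The hard part is the quaternary C9, which bears the benzyl group next to the ring fusion and must be set correctly relative to C5 across ring B while the exocyclic olefin is kept. The strategy rests on reading the skeleton from C9: if C8 is a carbonyl and the C9 methyl a carboxyl, C9 is the α-carbon of a β-keto ester, and the rest of the decalin is one chain, C7–C6–C5(CH3)=C10–C1–C2–C3–C4≡C11. Both ring bonds (C9–C10 and C4–C5) then lie on one E-olefin, and the alkyne delivers the exocyclic methylene.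

## Retrosynthetic reasoning

**Phenol and C8–H (25 ⇐ 24 ⇐ 23 ⇐ 22).** The phenol is kept as a methoxymethyl ether until the end, because an ester protecting group would not survive the organometallic and hydride steps, and the acetal is inert to all later steps. The C8–H bond is traced back to a C8–O bond, the oxalate 23 of tertiary alcohol 22. This oxygen is what remains of the ketone that the ring-forming step requires, so its removal costs no extra handle. The forward reaction must cleave a hindered tertiary C–O bond without acid and deliver hydrogen to the α face of C8.

**Arene ester (22 ⇐ 21).** The C5′–CO2CH3 bond is cut to a C5′–Br bond. A benzoate cannot pass the organometallic, hydride and hydrazone steps, whereas the bromide passes all of them. The carbonylation is placed before the radical deoxygenation because a stannyl radical would also take the bromine.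

**C9 methyl and C8 methyl (21 ⇐ 19 ⇐ 18 ⇐ 17 ⇐ 16).** The C9 methyl is traced back through aldehyde 19 and alcohol 18 to the axial ester of 16, and the C8 methyl to addition of a methyl nucleophile to the C8 ketone of 16. The forward steps must distinguish a ketone from a very hindered ester (addition first, then hydride). They must also take the aldehyde to the methyl group without strong base, since 19 is a β-hydroxy aldehyde that hot alkali would cleave by retro-aldol reaction; a tosylhydrazone (20) reduced under neutral conditions serves this purpose.

**Both rings (16 ⇐ 15).** The C9–C10 and C4–C5 bonds are cut together. This is the only place where two cuts return an acyclic chain in which every carbon of the decalin is already present and the oxidation needed to start the reaction (the β-keto ester) sits exactly at C8/C9. The gain is two rings, the exocyclic olefin and three stereocentres (C5, C9, C10) in one operation. The forward reaction has to close ring B in the endo sense, keep the ester axial, give the trans fusion, end on the alkyne by hydrogen abstraction and choose one face of the C9 radical under the influence of the ester auxiliary.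

**C9–C15 (15 ⇐ 11 + 14).** The benzyl group is attached by alkylating β-keto ester 11 with benzylic bromide 14. The bond is cut here because the doubly activated C9–H makes this the mildest C–C bond formation available, and because C15 must sit on the radical carbon before the cyclisation. The configuration formed at C9 in this step is irrelevant.

**Keto ester chain (11 ⇐ 7 + 8 + 9; 7 ⇐ 6 ⇐ 4 + 5; 4 ⇐ 2 + 3; 2 ⇐ 1).** The C8–C9 bond comes from acylation of 8 by acid 7 and alcoholysis of the adduct 10 with auxiliary 9, which introduces the hindered ester without strong base. The C6–C7 bond and the E geometry of C5=C10 come from an orthoester Claisen rearrangement of allylic alcohol 4 with 5. The C5–C10 bond comes from addition of 3 to aldehyde 2, the oxidation product of 1. The forward sequence has to deliver only the E-olefin and keep the terminal alkyne.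

**Benzylic bromide (14 ⇐ 13 ⇐ 12).** The bromide is made from the commercial benzylic alcohol 12 by phenol protection and a neutral bromination, so that the acetal is never exposed to acid.

## Alternatives that were turned down

**Alternative 1:** Ring A is taken as a preformed 2-methylcyclohexenone whose C10 carries the acyclic C9–C8–C7–C6 chain ending in a primary iodide (A2), and the C5–C6 bond is cut. In the forward sense KOtBu forms the extended dienolate by deprotonation at C1, and its α-carbon C5 displaces the iodide to close ring B. This gives the β,γ-enone A1 with quaternary C5 and a C1=C10 olefin, which is hydrogenated later, and the C4 ketone is methylenated. In its favour, C8 and C9 carry their final methyl groups from the start, so neither an ester-to-methyl nor a ketone-to-methyl sequence is needed. The closure is a classical, dependable reaction, and the C4 ketone is the direct precursor of the exocyclic olefin. On these points it is stronger than the chosen route. Against it, the key step forms one bond and one stereocentre. The real difficulty is moved into A2, which needs an acyclic quaternary C9 (methyl and arylmethyl) next to the tertiary C8 in defined absolute and relative configuration. That problem is harder than anything in the chosen route and has no short solution. The configuration at C5 would rely on induction from C9, where methyl and arylmethyl differ little in a chair transition state. The later hydrogenation must spare an aryl bromide and a benzyl-type ether. The chosen strategy spends steps on redox adjustment at C8 and C9, but reaches its cyclisation substrate 15 in eight steps, six of them in the longest line, from simple commercial materials and sets C5, C9 and C10 together.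

**Alternative 2:** The benzoate ring itself is disconnected (C1′–C6′ and C2′–C3′) into the bis-silyl ketene acetal A4 of the decalinyl propanoic acid and the pyrone A5. In the forward sense the electron-rich ketene acetal adds across the diene of A5, the bridged lactone decarboxylates, and loss of a silanol aromatises the ring to the silyl ether A3, one desilylation from 25. In its favour, the polarisation of A5 dictates the 1,2,5 substitution pattern, no aryl halide, carbonylation or phenol protecting group is needed, and the route is convergent. On the arene part it is clearly stronger than the chosen route, which spends three steps on protection, carbonylation and deprotection. Against it, the step creates no stereocentre and leaves the whole terpenoid problem untouched. A4 already needs the four stereocentres, the acid-sensitive exocyclic olefin and a two-carbon acid chain on the quaternary C9, so a second complete strategy of comparable length to the chosen one is required just to reach it. The nucleophilic carbon of A4 carries a neopentyl substituent, which slows the cycloaddition, and the hot aromatisation may move the C4=C11 double bond. The chosen strategy solves the stereochemical core in the same step that builds the rings.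

**Alternative 3:** Ring B is disconnected by an intermolecular [4+2] reaction (C5–C6 and C9–C10) into the diene A8 (C6–C9 with C15) and the dimenthyl mesaconate A7 (C4, C5, C10, C1). In the forward sense Et2AlCl promotes the cycloaddition to the cyclohexene trans-diester A6. In its favour, one step sets C5, C9 and C10, including both quaternary centres, C9 bears its real methyl group, the trans-diester maps onto the trans ring fusion, and the auxiliary of A7 is cheaper than 9. In number of stereocentres set it equals the chosen key step, and in auxiliary cost it is better. Against it, the reacting terminus of A8 is fully substituted, so one substituent must point inward in the s-cis diene, and the new C9–C10 bond joins a quaternary to a tertiary carbon. Such dienes are poor partners. The configuration at C9 depends at once on the geometrical purity of the tetrasubstituted olefin of A8, on the regiochemistry and on which ester of A7 lies endo (one must be exo), and none of these is secured. After the step ring A does not exist: two ester carbons must be joined through C2 and C3, the exocyclic methylene installed and C8 set by a face-selective reduction of C7=C8 that spares the aryl bromide, which is eight or more further steps. The chosen strategy closes both rings and installs the exocyclic olefin in the same event.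

Key step: step 9

## Route

Remark: α and β refer to the usual drawing with the C5 methyl β. Ar = 5-bromo-2-(methoxymethoxy)phenyl, Ar′ = 5-(methoxycarbonyl)-2-(methoxymethoxy)phenyl, R* = 8-phenylmenthyl. The C8 carbinol in 17–23 is drawn as the 8β-hydroxy epimer expected from axial attack; the 8-epimer would serve equally, because C8 becomes a radical in step 16.

Step 1
Reactants: 1 hex-5-yn-1-ol
Product: 2 hex-5-ynal
Conditions: PhI(OAc)2, TEMPO (cat.), CH2Cl2, rt
Reagents that add atoms: none
Why: Oxoammonium (TEMPO) oxidation of a primary alcohol stops at the aldehyde and leaves the terminal alkyne untouched; the volatile aldehyde is carried on as a dried solution.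

Step 2
Reactants: 2 hex-5-ynal; 3 isopropenylmagnesium bromide
Product: 4 2-methyloct-1-en-7-yn-3-ol (racemic)
Conditions: THF, −78 → −20 °C; then cold 1 M HCl
Reagents that add atoms: none
Why: Grignard 1,2-addition forms the C5–C10 bond; at low temperature addition to the aldehyde is much faster than metalation of the terminal alkyne, and the racemic carbinol centre is erased in step 3.

Step 3
Reactants: 4 2-methyloct-1-en-7-yn-3-ol; 5 triethyl orthoacetate
Product: 6 ethyl (E)-4-methyldec-4-en-9-ynoate
Conditions: 5 (5 equiv), EtCO2H (cat.), 140 °C, ethanol distilled off
Reagents that add atoms: none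
Why: Johnson–Claisen rearrangement of the mixed ketene acetal through a chair with the pentynyl chain equatorial (the 2-methyl group penalises the axial alternative) forms C6–C7 and sets the E-trisubstituted C5=C10 olefin.

Step 4
Reactants: 6 ethyl (E)-4-methyldec-4-en-9-ynoate
Product: 7 (E)-4-methyldec-4-en-9-ynoic acid
Conditions: LiOH·H2O, THF/MeOH/H2O, rt; then 1 M HCl
Reagents that add atoms: lithium hydroxide, [Li+].[OH-]
Why: Saponification of an unhindered ethyl ester; nothing else in the molecule is base-sensitive.

Step 5
Reactants: 7 (E)-4-methyldec-4-en-9-ynoic acid; 8 Meldrum's acid; 9 8-phenylmenthol (enantiomer chosen for the drawn configuration of 16)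
Product: 11 8-phenylmenthyl (E)-6-methyl-3-oxododec-6-en-11-ynoate, via acyl Meldrum's acid 10 (not isolated)
Conditions: 8, DCC, DMAP, CH2Cl2, 0 °C → rt, filter, evaporate; then 9, toluene, 110 °C
Reagents that add atoms: none
Why: C-Acylation of Meldrum's acid followed by thermal cycloreversion to an acylketene, which even a hindered secondary alcohol traps; the β-keto ester (C8–C9 bond) is formed without strong base, so alkyne and olefin are untouched.

Step 6
Reactants: 12 5-bromo-2-hydroxybenzyl alcohol
Product: 13 [5-bromo-2-(methoxymethoxy)phenyl]methanol
Conditions: MOMCl (1.05 equiv), K2CO3, acetone, 0 °C → rt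
Reagents that add atoms: chloromethyl methyl ether, COCCl
Why: Williamson-type O-alkylation; carbonate deprotonates only the phenol, and the phenoxide is far more nucleophilic than the neutral benzylic alcohol.

Step 7
Reactants: 13 [5-bromo-2-(methoxymethoxy)phenyl]methanol
Product: 14 4-bromo-2-(bromomethyl)-1-(methoxymethoxy)benzene
Conditions: CBr4, PPh3, CH2Cl2, 0 °C
Reagents that add atoms: carbon tetrabromide, BrC(Br)(Br)Br
Why: Appel reaction; the neutral conditions convert the benzylic alcohol into the bromide without cleaving the acetal.

Step 8
Reactants: 11 8-phenylmenthyl (E)-6-methyl-3-oxododec-6-en-11-ynoate; 14 4-bromo-2-(bromomethyl)-1-(methoxymethoxy)benzene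
Product: 15 8-phenylmenthyl (E)-2-(ArCH2)-6-methyl-3-oxododec-6-en-11-ynoate (mixture at C2)
Conditions: K2CO3, acetone, rt → 45 °C
Reagents that add atoms: none
Why: C-Alkylation of the β-keto ester enolate by a reactive benzylic bromide (SN2) forms C9–C15; one equivalent of electrophile and the bulk of the product prevent dialkylation, and the configuration formed at C9 does not matter because C9 becomes planar in step 9.

Step 9
Reactants: 15 8-phenylmenthyl (E)-2-(ArCH2)-6-methyl-3-oxododec-6-en-11-ynoate
Product: 16 trans-decalin keto ester (C4=C11; 8-oxo; 9β-CO2R* axial; 9α-CH2Ar; 5β-CH3; 10α-H)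
Conditions: Mn(OAc)3·2H2O (2.2 equiv), Yb(OTf)3 (1 equiv), degassed EtOH, 0 °C → rt
Reagents that add atoms: none
Why: Yb(OTf)3 speeds the enolisation of the 2-substituted β-keto ester, which is the slow step for this class, and the manganese enolate loses divalent manganese by electron transfer to give the electrophilic tertiary C9 radical. This radical adds to C10 of the electron-rich E-olefin in a 6-endo-trig closure (ring B, C9–C10), endo being favoured because it avoids the substituted olefin carbon and produces the tertiary C5 radical. The closure runs through a chair with the C8 carbonyl in the ring and the ketone oxygen, not C7, next to the arylmethyl group, which places the ester axial and C15 equatorial and so fixes C9 relative to C10. The C5 radical then closes ring A by a 6-exo-dig attack on the alkyne (C4–C5) from the face anti to the C9–C10 bond, the tether being equatorial on C10, which gives the trans fusion with the C5 methyl syn to the axial ester. The vinyl radical at C11 takes hydrogen from ethanol to leave C4=C11, the hydroxyethyl radical consumes the second equivalent of trivalent manganese, and without Cu(OAc)2 the tertiary C5 radical is not oxidised before it cyclises. For the absolute sense, the phenyl ring of the auxiliary covers one face of the planar ester-conjugated radical so that C10 bonds on the other; with the ester carbonyl s-cis to C8 and the appropriate enantiomer of 9, this should be the face that leads to the configuration drawn, a point that an X-ray structure of 16 (bromine as heavy atom) should settle before material is carried forward. The closest known reaction type is the oxidative radical polycyclisation of unsaturated 2-alkyl β-keto esters with Mn(OAc)3, including 8-phenylmenthyl esters and alkyne terminators. The step needs endo regioselectivity, the axial ester, the trans fusion and facial selectivity; the first three come from the olefin substitution pattern and the chair, the last from the auxiliary.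

Step 10
Reactants: 16 trans-decalin keto ester
Product: 17 tertiary alcohol (8α-CH3; 8β-OH; 9β-CO2R*; 9α-CH2Ar)
Conditions: MeMgBr, dried CeCl3, THF, −78 °C; then AcOH/THF at −78 °C
Reagents that add atoms: methylmagnesium bromide, C[Mg]Br
Why: Organocerium 1,2-addition; the weakly basic, oxophilic reagent adds to the hindered, enolisable C8 ketone without deprotonation at C7 and without touching the hindered ester, the aryl bromide or the acetal. Axial attack anti to the axial ester is expected, and the cold quench avoids retro-aldol opening of the β-alkoxy ester.

Step 11
Reactants: 17 tertiary alcohol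
Product: 18 diol (9β-CH2OH; 8β-OH; 8α-CH3; 9α-CH2Ar)
Conditions: LiAlH4, THF, 0 → 45 °C; aq. NaOH work-up
Reagents that add atoms: none
Why: Hydride reduction of the ester to the neopentyl primary alcohol, assisted by the neighbouring C8 alkoxide; the auxiliary 9 is released and recovered, and the moderate temperature spares the aryl bromide.

Step 12
Reactants: 18 diol
Product: 19 β-hydroxy aldehyde (9β-CHO; 8β-OH)
Conditions: Dess–Martin periodinane, pyridine, CH2Cl2, 0 °C → rt
Reagents that add atoms: none
Why: Dess–Martin oxidation takes the primary alcohol to the aldehyde while the tertiary alcohol cannot react; the buffered non-basic medium leaves the β-hydroxy aldehyde, which has no α-hydrogen, intact.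

Step 13
Reactants: 19 β-hydroxy aldehyde
Product: 21 bromo carbinol (9β-CH3; 8β-OH; 8α-CH3; 9α-CH2Ar), via tosylhydrazone 20 (not isolated)
Conditions: TsNHNH2, 4 Å MS, THF, 40 °C; then catecholborane, CHCl3, 0 °C → rt; NaOAc·3H2O, 60 °C
Reagents that add atoms: none
Why: Reductive deoxygenation of the aldehyde through its tosylhydrazone, the mild relative of the Wolff–Kishner reduction: the borane reduces C=N, and acetate-induced loss of sulfinate and N2 from the diazene leaves the C9 methyl. The neutral conditions avoid the retro-aldol cleavage that hot alkali would cause in this β-hydroxy aldehyde and tolerate the aryl bromide and the olefin.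

Step 14
Reactants: 21 bromo carbinol
Product: 22 methyl benzoate carbinol (Ar′; 8β-OH)
Conditions: Pd(OAc)2 (5 mol %), Xantphos (10 mol %), CO (1 atm), Et3N, MeOH/toluene, 70 °C
Reagents that add atoms: carbon monoxide, [C-]#[O+]; methanol, CO
Why: Palladium-catalysed alkoxycarbonylation: oxidative addition of zerovalent palladium into the unhindered C–Br bond, CO insertion and methanolysis of the acyl palladium; the tertiary alcohol, the acetal and the 1,1-disubstituted olefin are inert.

Step 15
Reactants: 22 methyl benzoate carbinol
Product: 23 tertiary methyl oxalate (8β-OC(O)CO2CH3)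
Conditions: ClC(O)CO2Me, Et3N, DMAP, CH2Cl2, 0 °C → rt
Reagents that add atoms: methyl chlorooxoacetate, COC(=O)C(=O)Cl
Why: Acylation of the tertiary alcohol by the highly electrophilic acylpyridinium of the chlorooxoacetate; the oxalate is the radical leaving group for step 16.

Step 16
Reactants: 23 tertiary methyl oxalate
Product: 24 dictyoceratin C methoxymethyl ether (8β-CH3; 8α-H)
Conditions: Bu3SnH, AIBN (cat.), toluene, 110 °C, slow addition
Reagents that add atoms: none
Why: Radical deoxygenation of a tertiary alkyl oxalate in a Barton–McCombie-type chain: the stannyl radical adds to the oxalate, C8–O homolysis gives the tertiary radical, and Bu3SnH delivers hydrogen to the α face (axial attack, anti to the axial C9 methyl), which places the C8 methyl equatorial. The step follows the carbonylation because Bu3SnH would also reduce the aryl bromide.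

Step 17
Reactants: 24 dictyoceratin C methoxymethyl ether
Product: 25 dictyoceratin C
Conditions: conc. HCl (cat.), MeOH, rt
Reagents that add atoms: none
Why: Acid-catalysed acetal exchange with methanol frees the phenol; transesterification of the methyl ester in methanol is degenerate, and dilute acid at room temperature should be too weak to move the exocyclic olefin into ring A.

## Compound list

1 | hex-5-yn-1-ol | C#CCCCCO | starting material
2 | hex-5-ynal | C#CCCCC=O | intermediate
3 | isopropenylmagnesium bromide | CC(=C)[Mg]Br | starting material
4 | 2-methyloct-1-en-7-yn-3-ol (racemic) | C=C(C)C(O)CCCC#C | intermediate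
5 | triethyl orthoacetate | CCOC(C)(OCC)OCC | starting material
6 | ethyl (E)-4-methyldec-4-en-9-ynoate | CCOC(=O)CC/C(C)=C/CCCC#C | intermediate
7 | (E)-4-methyldec-4-en-9-ynoic acid | OC(=O)CC/C(C)=C/CCCC#C | intermediate
8 | Meldrum's acid (2,2-dimethyl-1,3-dioxane-4,6-dione) | CC1(C)OC(=O)CC(=O)O1 | starting material
9 | 8-phenylmenthol (one enantiomer; the auxiliary is drawn without stereodescriptors here and in 11 and 15–17) | CC(C)(c1ccccc1)C1CCC(C)CC1O | starting material
10 | acyl Meldrum's acid, 5-[(E)-1-hydroxy-4-methyldec-4-en-9-ynylidene]-2,2-dimethyl-1,3-dioxane-4,6-dione (not isolated) | CC1(C)OC(=O)C(=C(O)CC/C(C)=C/CCCC#C)C(=O)O1 | intermediate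
11 | 8-phenylmenthyl (E)-6-methyl-3-oxododec-6-en-11-ynoate | CC(C)(c1ccccc1)C1CCC(C)CC1OC(=O)CC(=O)CC/C(C)=C/CCCC#C | intermediate
12 | 5-bromo-2-hydroxybenzyl alcohol | OCc1cc(Br)ccc1O | starting material
13 | [5-bromo-2-(methoxymethoxy)phenyl]methanol | OCc1cc(Br)ccc1OCOC | intermediate
14 | 4-bromo-2-(bromomethyl)-1-(methoxymethoxy)benzene | BrCc1cc(Br)ccc1OCOC | intermediate
15 | 8-phenylmenthyl (E)-2-{[5-bromo-2-(methoxymethoxy)phenyl]methyl}-6-methyl-3-oxododec-6-en-11-ynoate (mixture at C2) | CC(C)(c1ccccc1)C1CCC(C)CC1OC(=O)C(Cc1cc(Br)ccc1OCOC)C(=O)CC/C(C)=C/CCCC#C | intermediate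
16 | trans-decalin keto ester: 4-methylene, 8-oxo, 9β-(8-phenylmenthyloxycarbonyl), 9α-(ArCH2), 5β-methyl, 10α-H | C=C1CCC[C@H]2[C@](C(=O)OC4CC(C)CCC4C(C)(C)c5ccccc5)(Cc3cc(Br)ccc3OCOC)C(=O)CC[C@]12C | intermediate
17 | tertiary alcohol: as 16 with 8β-hydroxy and 8α-methyl | C=C1CCC[C@H]2[C@](C(=O)OC4CC(C)CCC4C(C)(C)c5ccccc5)(Cc3cc(Br)ccc3OCOC)[C@@](C)(O)CC[C@]12C | intermediate
18 | diol: 9β-hydroxymethyl, 8β-hydroxy, 8α-methyl, 9α-(ArCH2), 5β-methyl, 4-methylene trans-decalin | C=C1CCC[C@H]2[C@](CO)(Cc3cc(Br)ccc3OCOC)[C@@](C)(O)CC[C@]12C | intermediate
19 | β-hydroxy aldehyde: 9β-formyl analogue of 18 | C=C1CCC[C@H]2[C@](C=O)(Cc3cc(Br)ccc3OCOC)[C@@](C)(O)CC[C@]12C | intermediate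
20 | (E)-tosylhydrazone of 19 (not isolated) | C=C1CCC[C@H]2[C@](/C=N/NS(=O)(=O)c4ccc(C)cc4)(Cc3cc(Br)ccc3OCOC)[C@@](C)(O)CC[C@]12C | intermediate
21 | bromo carbinol: 9β-methyl, 8β-hydroxy, 8α-methyl, 9α-(ArCH2) | C=C1CCC[C@H]2[C@](C)(Cc3cc(Br)ccc3OCOC)[C@@](C)(O)CC[C@]12C | intermediate
22 | methyl benzoate carbinol: as 21 with CO2CH3 in place of Br | C=C1CCC[C@H]2[C@](C)(Cc3cc(C(=O)OC)ccc3OCOC)[C@@](C)(O)CC[C@]12C | intermediate
23 | tertiary methyl oxalate of 22 | C=C1CCC[C@H]2[C@](C)(Cc3cc(C(=O)OC)ccc3OCOC)[C@@](C)(OC(=O)C(=O)OC)CC[C@]12C | intermediate
24 | dictyoceratin C methoxymethyl ether | C=C1CCC[C@H]2[C@](C)(Cc3cc(C(=O)OC)ccc3OCOC)[C@@H](C)CC[C@]12C | intermediate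
25 | dictyoceratin C, methyl 4-hydroxy-3-{[(1R,2S,4aS,8aS)-1,2,4a-trimethyl-5-methylidenedecahydronaphthalen-1-yl]methyl}benzoate | C=C1CCC[C@H]2[C@](C)(Cc3cc(C(=O)OC)ccc3O)[C@@H](C)CC[C@]12C | target

## Step count and least certain steps

Total step count: 17. Longest linear sequence: 15 steps (steps 1–5 and 8–17); the benzylic bromide branch is steps 6–7.

**Step 9 (key step).** Three things may go wrong. The shielding by the auxiliary may select poorly, because the sense depends on which rotamer of the ester-conjugated radical reacts. Binding of Yb(OTf)3 to both carbonyl oxygens may hold the radical in the U-shaped form, whose chair places the ester equatorial; this would erode the C9/C5 relation. The C5 radical may be quenched by the solvent before it reaches the alkyne.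

The fallback reverses the order of cyclisation and benzylation and sets out from acid 7. Acylation of 8 and alcoholysis of 10 with the auxiliary (+)-8-phenylmenthol F1 would give the 2-unsubstituted keto ester F2. Its cyclisation under the conditions of step 9 runs through the metal-chelated enol radical, the best-precedented case for this auxiliary class; that chair has the ester equatorial, and the shielding model calls for the (+)-auxiliary to reach the drawn ring fusion. It should give the bicyclic keto ester F3 (C9 labile). Alkylation of the enolate of F3 with 14 (K2CO3, acetone) should occur from the α face, away from the 1,3-diaxial C5 methyl, to give the axial-ester keto ester F4. Methyl addition as in step 10 would give carbinol F5, and LiAlH4 as in step 11 releases F1 and returns to the route at 18.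

**Step 10.** Deprotonation at C7 may compete with addition at the very congested carbonyl, and the metal β-alkoxy ester may open by retro-aldol reaction if it warms. The fallback sets out from 16 and removes the ester before the methyl group is added. LiAlH4 would reduce ketone and ester to the diol F6. TEMPO/PhI(OAc)2 would oxidise only the primary alcohol, to the hydroxy aldehyde F7. The tosylhydrazone F8, reduced as in step 13, would give the secondary alcohol F9. Dess–Martin oxidation would give the ketone F10, which no longer has a β-ester, and MeMgBr/CeCl3 addition to it returns to the route at 21.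

**Step 13.** Condensation at the neopentyl aldehyde may be slow, excess borane may hydroborate the exocyclic olefin on heating, or the β-hydroxy hydrazone may fragment. The fallback sets out from 18 and replaces carbonyl deoxygenation by radical dehalogenation. I2/PPh3/imidazole (toluene, 80 °C) would convert the primary alcohol into the neopentyl iodide F11. Bu3SnH (1.1 equiv) with Et3B/air at rt should reduce the C–I bond selectively, because alkyl iodides transfer iodine to stannyl radicals far faster than aryl bromides transfer bromine. This returns to the route at 21.

**Step 16 (with step 15).** Acylation of the tertiary alcohol flanked by a quaternary carbon may stay incomplete, and hydrogen transfer to the β face of the C8 radical would give the C8 epimer. The fallback sets out from 18 and cleaves the C8–O bond from a cyclic derivative while C9 still carries a larger axial group. Carbonylation as in step 14 would give the ester diol F12. 1,1′-Thiocarbonyldiimidazole with DMAP in hot toluene would close the cyclic thionocarbonate F13; this is possible because the 8β-hydroxyl is gauche to the axial CH2O. Bu3SnH/AIBN opens it at the tertiary carbon and reduces the C8 radical from the α face, and K2CO3/MeOH then frees the primary alcohol F14. Its xanthate F15 (NaH, CS2, MeI) would be reduced by Bu3SnH/AIBN in xylene at 140 °C (Barton–McCombie reaction), which returns to the route at 24.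

## Further compounds

F1 | step 9 | (+)-8-phenylmenthol, (1S,2R,5S) | CC(C)(c1ccccc1)[C@H]1CC[C@H](C)C[C@@H]1O
F2 | step 9 | (+)-8-phenylmenthyl (E)-6-methyl-3-oxododec-6-en-11-ynoate | CC(C)(c1ccccc1)[C@H]1CC[C@H](C)C[C@@H]1OC(=O)CC(=O)CC/C(C)=C/CCCC#C
F3 | step 9 | (+)-8-phenylmenthyl 5β-methyl-4-methylene-8-oxo-10α-H-trans-decalin-9-carboxylate (C9 labile) | C=C1CCC[C@H]2C(C(=O)O[C@H]3C[C@@H](C)CC[C@@H]3C(C)(C)c4ccccc4)C(=O)CC[C@]12C
F4 | step 9 | 9α-(ArCH2) derivative of F3 with the (+)-8-phenylmenthyl ester axial (9β) | C=C1CCC[C@H]2[C@](C(=O)O[C@H]4C[C@@H](C)CC[C@@H]4C(C)(C)c5ccccc5)(Cc3cc(Br)ccc3OCOC)C(=O)CC[C@]12C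
F5 | step 9 | 8β-hydroxy-8α-methyl carbinol from F4, with the (+)-8-phenylmenthyl ester | C=C1CCC[C@H]2[C@](C(=O)O[C@H]4C[C@@H](C)CC[C@@H]4C(C)(C)c5ccccc5)(Cc3cc(Br)ccc3OCOC)[C@@](C)(O)CC[C@]12C
F6 | step 10 | diol: 9β-hydroxymethyl, 8β-hydroxy (secondary), 9α-(ArCH2) | C=C1CCC[C@H]2[C@](CO)(Cc3cc(Br)ccc3OCOC)[C@@H](O)CC[C@]12C
F7 | step 10 | hydroxy aldehyde: 9β-formyl, 8β-hydroxy | C=C1CCC[C@H]2[C@](C=O)(Cc3cc(Br)ccc3OCOC)[C@@H](O)CC[C@]12C
F8 | step 10 | (E)-tosylhydrazone of F7 | C=C1CCC[C@H]2[C@](/C=N/NS(=O)(=O)c4ccc(C)cc4)(Cc3cc(Br)ccc3OCOC)[C@@H](O)CC[C@]12C
F9 | step 10 | secondary alcohol: 9β-methyl, 8β-hydroxy | C=C1CCC[C@H]2[C@](C)(Cc3cc(Br)ccc3OCOC)[C@@H](O)CC[C@]12C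
F10 | step 10 | ketone: 9β-methyl, 8-oxo | C=C1CCC[C@H]2[C@](C)(Cc3cc(Br)ccc3OCOC)C(=O)CC[C@]12C
F11 | step 13 | neopentyl iodide: 9β-iodomethyl, 8β-hydroxy, 8α-methyl | C=C1CCC[C@H]2[C@](CI)(Cc3cc(Br)ccc3OCOC)[C@@](C)(O)CC[C@]12C
F12 | step 16 | ester diol: analogue of 18 with CO2CH3 in place of Br | C=C1CCC[C@H]2[C@](CO)(Cc3cc(C(=O)OC)ccc3OCOC)[C@@](C)(O)CC[C@]12C
F13 | step 16 | cyclic thionocarbonate of F12 (1,3-dioxane-2-thione across C9–CH2O and C8–O) | C=C1CCC[C@H]2[C@@]3(Cc4cc(C(=O)OC)ccc4OCOC)COC(=S)O[C@@]3(C)CC[C@]12C
F14 | step 16 | primary alcohol: 9β-hydroxymethyl, 8β-methyl, 8α-H | C=C1CCC[C@H]2[C@](CO)(Cc3cc(C(=O)OC)ccc3OCOC)[C@@H](C)CC[C@]12C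
F15 | step 16 | S-methyl xanthate of F14 | C=C1CCC[C@H]2[C@](COC(=S)SC)(Cc3cc(C(=O)OC)ccc3OCOC)[C@@H](C)CC[C@]12C
A1 | alternative 1 | bicyclic β,γ-enone with C1=C10 olefin and 4-oxo group | O=C1CCC=C2[C@](C)(Cc3cc(Br)ccc3OCc4ccc(OC)cc4)[C@@H](C)CC[C@]12C
A2 | alternative 1 | 3-(1-aryl-5-iodo-2,3-dimethylpentan-2-yl)-2-methylcyclohex-2-enone | O=C1CCCC([C@](C)(Cc2cc(Br)ccc2OCc3ccc(OC)cc3)[C@@H](C)CCI)=C1C
A3 | alternative 2 | trimethylsilyl ether of dictyoceratin C | C=C1CCC[C@H]2[C@](C)(Cc3cc(C(=O)OC)ccc3O[Si](C)(C)C)[C@@H](C)CC[C@]12C
A4 | alternative 2 | bis(trimethylsilyl) ketene acetal of the 3-(decalin-9-yl)propanoic acid | C=C1CCC[C@H]2[C@](C)(CC=C(O[Si](C)(C)C)O[Si](C)(C)C)[C@@H](C)CC[C@]12C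
A5 | alternative 2 | methyl coumalate | COC(=O)C1=COC(=O)C=C1
A6 | alternative 3 | ring B cyclohexene trans-diester (di-(−)-menthyl) | CC(C)[C@@H]1CC[C@@H](C)C[C@H]1OC(=O)[C@H]2[C@](C)(Cc3cc(Br)ccc3O[Si](C(C)C)(C(C)C)C(C)C)C(C)=CC[C@]2(C)C(=O)O[C@@H]1C[C@H](C)CC[C@H]1C(C)C
A7 | alternative 3 | di-(−)-menthyl mesaconate | CC(C)[C@@H]1CC[C@@H](C)C[C@H]1OC(=O)/C(C)=C/C(=O)O[C@@H]1C[C@H](C)CC[C@H]1C(C)C
A8 | alternative 3 | (E)-5-aryl-3,4-dimethylpenta-1,3-diene (aryl = 5-bromo-2-triisopropylsilyloxyphenyl) | C=C/C(C)=C(C)/Cc1cc(Br)ccc1O[Si](C(C)C)(C(C)C)C(C)C
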